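**Plan**

- Ring C of the target is a six-membered aryl ketone. C4 can be carried as the silyl enol ether of an aryl methyl ketone on C4a, and C2 is an allylic aryl ether carbon bearing a vinyl group, so the C3–C4 bond is cut as the C3=C4 bond of a 4-silyloxy-2H-chromene.
- Further cuts: O1–C2 (allylic etherification with a cinnamyl carbonate that brings ring B), C4a–C4 (acylation of an aryllithium) and C6–C1′ (aryllithium plus aldehyde, then dehydration).
- Forward: ring A is built from phloroglucinol with the C10 chain placed between two MOM ethers. The acetyl group is then placed ortho to the third oxygen, the O1–C2 ether is made, and ring C is closed last by metathesis, followed by unmasking.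
- Stereochemistry: C3′ comes unchanged from (S)-citronellal; C2 is set by the chiral iridium phosphoramidite catalyst; the E alkene comes from a syn-elimination.
- Regiochemistry on ring A is fixed by the mirror symmetry of the 4-substituted 3,5-bis(methoxymethoxy)phenol.

Key step: step 13

Assumption: the (Sa,Sc,Sc) enantiomer of the phosphoramidite ligand is taken to deliver the 2S ether in step 11; if the sense of induction proves opposite, its antipode is used.

**Route**

Step 1
Reactants: 1 methyl (2E)-3-(4-hydroxyphenyl)prop-2-enoate (methyl p-coumarate)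
Product: 2 methyl (2E)-3-[4-(methoxymethoxy)phenyl]prop-2-enoate
Conditions: MeOCH2Cl, i-Pr2NEt, CH2Cl2, 0 °C → rt
Reagents that add atoms: chloromethyl methyl ether, COCCl
Why: O-alkylation of the phenol with chloromethyl methyl ether (methoxymethyl protection) is routine and the enoate is inert to the hindered amine base.

Step 2
Reactants: 2 methyl (2E)-3-[4-(methoxymethoxy)phenyl]prop-2-enoate
Product: 3 (2E)-3-[4-(methoxymethoxy)phenyl]prop-2-en-1-ol
Conditions: i-Bu2AlH (2.2 equiv), CH2Cl2, −78 °C; aq. potassium sodium tartrate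
Reagents that add atoms: none
Why: i-Bu2AlH reduces the α,β-unsaturated ester by 1,2-hydride delivery to the allylic alcohol at low temperature (ester reduction), leaving the E alkene and the aryl acetal untouched.

Step 3
Reactants: 3 (2E)-3-[4-(methoxymethoxy)phenyl]prop-2-en-1-ol
Product: 4 (2E)-3-[4-(methoxymethoxy)phenyl]prop-2-en-1-yl methyl carbonate
Conditions: ClCO2Me, pyridine, CH2Cl2, 0 °C
Reagents that add atoms: methyl chloroformate, COC(=O)Cl
Why: Acylation of the primary allylic alcohol with a chloroformate gives the methyl carbonate, the leaving group that ionises under iridium catalysis in step 11.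

Step 4
Reactants: 5 benzene-1,3,5-triol (phloroglucinol)
Product: 6 3,5-bis(methoxymethoxy)phenol
Conditions: MeOCH2Cl (2.0 equiv), i-Pr2NEt, THF/DMF, 0 °C → rt; chromatography
Reagents that add atoms: chloromethyl methyl ether, COCCl
Why: Twofold Williamson-type etherification of the threefold-symmetric triol can differ only in degree, so the bis-ether is separated from mono- and tris-ether (both recyclable after acid hydrolysis) without any regiochemical issue.

Step 5
Reactants: 6 3,5-bis(methoxymethoxy)phenol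
Product: 7 [3,5-bis(methoxymethoxy)phenoxy]tri(propan-2-yl)silane
Conditions: i-Pr3SiCl, imidazole, DMF, rt
Reagents that add atoms: chlorotri(propan-2-yl)silane, CC(C)[Si](Cl)(C(C)C)C(C)C
Why: Silylation of the remaining phenol gives a bulky ether that neither directs lithiation nor is attacked by n-BuLi, which reserves the site between the two acetal oxygens for metalation.

Step 6
Reactants: 7 [3,5-bis(methoxymethoxy)phenoxy]tri(propan-2-yl)silane; 8 (3S)-3,7-dimethyloct-6-enal ((S)-citronellal)
Product: 10 (1RS,3S)-1-[2,6-bis(methoxymethoxy)-4-(triisopropylsilyloxy)phenyl]-3,7-dimethyloct-6-en-1-ol (both C1 epimers), via 2,6-bis(methoxymethoxy)-4-(triisopropylsilyloxy)phenyllithium 9 (not isolated)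
Conditions: n-BuLi, THF, 0 °C; then 8, −78 → 0 °C; H2O
Reagents that add atoms: none
Why: Directed ortho-metalation takes place at the one position flanked by two coordinating OCH2OMe groups and the aryllithium adds to the aldehyde (1,2-addition); the carbinol centre forms unselectively and is destroyed in step 7, while C3 of the aldehyde is not enolisable and keeps its S configuration.

Step 7
Reactants: 10 (1RS,3S)-1-[2,6-bis(methoxymethoxy)-4-(triisopropylsilyloxy)phenyl]-3,7-dimethyloct-6-en-1-ol
Product: 11 {4-[(1E,3S)-3,7-dimethylocta-1,6-dien-1-yl]-3,5-bis(methoxymethoxy)phenoxy}tri(propan-2-yl)silane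
Conditions: Burgess reagent (MeO2CN−SO2N+Et3), toluene, rt → 50 °C
Reagents that add atoms: none
Why: Burgess dehydration proceeds through the sulfamate ester and intramolecular syn-elimination; the only β-hydrogens are on C2′, so only the conjugated alkene can form, the trans arrangement of aryl and alkyl is favoured, and the internally delivered base should outrun capture of the benzylic cation by the distal alkene.

Step 8
Reactants: 11 {4-[(1E,3S)-3,7-dimethylocta-1,6-dien-1-yl]-3,5-bis(methoxymethoxy)phenoxy}tri(propan-2-yl)silane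
Product: 12 4-[(1E,3S)-3,7-dimethylocta-1,6-dien-1-yl]-3,5-bis(methoxymethoxy)phenol
Conditions: Bu4NF, THF, 0 °C; H2O
Reagents that add atoms: none
Why: Fluoride-mediated cleavage of the aryl silyl ether is selective for silicon and leaves acetals and alkenes untouched.

Step 9
Reactants: 12 4-[(1E,3S)-3,7-dimethylocta-1,6-dien-1-yl]-3,5-bis(methoxymethoxy)phenol
Product: 13 5-(1-ethoxyethoxy)-2-[(1E,3S)-3,7-dimethylocta-1,6-dien-1-yl]-1,3-bis(methoxymethoxy)benzene (both acetal epimers)
Conditions: ethyl vinyl ether, PPTS (cat.), CH2Cl2, 0 °C → rt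
Reagents that add atoms: ethyl vinyl ether, C=COCC
Why: Acid-catalysed addition of the phenol to ethyl vinyl ether (acetalisation) installs a second ortho-directing group that is far more acid-labile than the MOM ethers; the new acetal centre is unselective and is removed in step 10.

Step 10
Reactants: 13 5-(1-ethoxyethoxy)-2-[(1E,3S)-3,7-dimethylocta-1,6-dien-1-yl]-1,3-bis(methoxymethoxy)benzene
Product: 16 1-{6-hydroxy-3-[(1E,3S)-3,7-dimethylocta-1,6-dien-1-yl]-2,4-bis(methoxymethoxy)phenyl}ethan-1-one, via 2-(1-ethoxyethoxy)-5-[(1E,3S)-3,7-dimethylocta-1,6-dien-1-yl]-4,6-bis(methoxymethoxy)phenyllithium 14 (not isolated), via 1-{6-(1-ethoxyethoxy)-3-[(1E,3S)-3,7-dimethylocta-1,6-dien-1-yl]-2,4-bis(methoxymethoxy)phenyl}ethan-1-one 15 (not isolated)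
Conditions: n-BuLi, THF, 0 °C; then MeC(O)N(OMe)Me, −78 → 0 °C; H2O; crude product in MeOH, PPTS (cat.), rt
Reagents that add atoms: N-methoxy-N-methylacetamide, CC(=O)N(C)OC
Why: Directed ortho-metalation can only occur at the two equivalent ring positions between the ethoxyethyl and a MOM oxygen, the aryllithium is acylated by the Weinreb amide through a chelate that stops at the ketone, and PPTS-catalysed transacetalisation in methanol removes only the more labile ethoxyethyl acetal, so the acetyl group ends up ortho to the free hydroxyl by symmetry.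

Step 11
Reactants: 16 1-{6-hydroxy-3-[(1E,3S)-3,7-dimethylocta-1,6-dien-1-yl]-2,4-bis(methoxymethoxy)phenyl}ethan-1-one; 4 (2E)-3-[4-(methoxymethoxy)phenyl]prop-2-en-1-yl methyl carbonate
Product: 18 1-{6-{[(1S)-1-[4-(methoxymethoxy)phenyl]prop-2-en-1-yl]oxy}-3-[(1E,3S)-3,7-dimethylocta-1,6-dien-1-yl]-2,4-bis(methoxymethoxy)phenyl}ethan-1-one, via sodium 2-acetyl-4-[(1E,3S)-3,7-dimethylocta-1,6-dien-1-yl]-3,5-bis(methoxymethoxy)phenolate 17 (not isolated)
Conditions: NaH (1.0 equiv), THF, 0 °C; then 4 (1.2 equiv), [Ir(cod)Cl]2 (2 mol%), (Sa,Sc,Sc)-O,O′-(1,1′-binaphthalene-2,2′-diyl) N,N-bis(1-phenylethyl)phosphoramidite (4 mol%), THF, rt → 40 °C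
Reagents that add atoms: none
Why: In this iridium-catalysed asymmetric allylic etherification the aryloxide attacks the aryl-substituted terminus of the allyliridium intermediate formed from the carbonate, giving the branched ether, and the phosphoramidite-derived metallacycle controls the face of attack and hence the S configuration at C2.

Step 12
Reactants: 18 1-{6-{[(1S)-1-[4-(methoxymethoxy)phenyl]prop-2-en-1-yl]oxy}-3-[(1E,3S)-3,7-dimethylocta-1,6-dien-1-yl]-2,4-bis(methoxymethoxy)phenyl}ethan-1-one
Product: 19 tert-butyl{[1-(2-{[(1S)-1-[4-(methoxymethoxy)phenyl]prop-2-en-1-yl]oxy}-5-[(1E,3S)-3,7-dimethylocta-1,6-dien-1-yl]-4,6-bis(methoxymethoxy)phenyl)ethenyl]oxy}dimethylsilane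
Conditions: Et3N (3 equiv), t-BuMe2SiOTf (1.3 equiv), CH2Cl2, −78 → 0 °C
Reagents that add atoms: tert-butyldimethylsilyl trifluoromethanesulfonate, CC(C)(C)[Si](C)(C)OS(=O)(=O)C(F)(F)F
Why: Soft enolisation of the methyl ketone with silyl triflate and triethylamine (silyl enol ether formation) has only one enolisable position, and amine-buffered triflate at low temperature should spare the MOM ethers and the ionisable C2–O1 bond.

Step 13
Reactants: 19 tert-butyl{[1-(2-{[(1S)-1-[4-(methoxymethoxy)phenyl]prop-2-en-1-yl]oxy}-5-[(1E,3S)-3,7-dimethylocta-1,6-dien-1-yl]-4,6-bis(methoxymethoxy)phenyl)ethenyl]oxy}dimethylsilane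
Product: 20 tert-butyl({(2S)-6-[(1E,3S)-3,7-dimethylocta-1,6-dien-1-yl]-5,7-bis(methoxymethoxy)-2-[4-(methoxymethoxy)phenyl]-2H-chromen-4-yl}oxy)dimethylsilane
Conditions: second-generation Grubbs catalyst RuCl2(H2IMes)(PCy3)(=CHPh) (10 mol%), degassed toluene (0.005 M), 60 °C, Ar
Reagents that add atoms: none
Why: The ruthenium benzylidene should initiate at the monosubstituted vinyl group of the allylic ether, the resulting alkylidene adds across the 1,1-disubstituted silyl enol ether in an intramolecular [2+2] step, and cycloreversion of the ruthenacyclobutane forms C3=C4 and passes on Ru=CH2, so that ethene is the only by-product. The closest known reaction type is the ring-closing metathesis of olefin-tethered silyl enol ethers, which gives cyclic silyl enol ethers including benzo-fused six-membered ones from ortho-(1-silyloxyvinyl)aryl allyl systems. Ring C closes as a six-membered ring by ring-closing metathesis between the vinyl group on C2 and the enol ether carbon C4, the new double bond being endocyclic. No stereocentre is created, and C2 is not a reacting centre and keeps the configuration set in step 11. The step needs chemoselectivity for the two terminal alkenes over the side-chain alkenes, which the substrate secures because the styrenyl alkene is 1,2-disubstituted and flanked by two ortho MOM ethers and the distal alkene is trisubstituted, while high dilution favours the intramolecular event. Neutral conditions at 60 °C or below should leave the ionisable C2–O1 ether intact and stay below the onset of an aromatic Claisen rearrangement.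

Step 14
Reactants: 20 tert-butyl({(2S)-6-[(1E,3S)-3,7-dimethylocta-1,6-dien-1-yl]-5,7-bis(methoxymethoxy)-2-[4-(methoxymethoxy)phenyl]-2H-chromen-4-yl}oxy)dimethylsilane
Product: 21 (2S)-6-[(1E,3S)-3,7-dimethylocta-1,6-dien-1-yl]-5,7-bis(methoxymethoxy)-2-[4-(methoxymethoxy)phenyl]-2,3-dihydro-4H-chromen-4-one
Conditions: Bu4NF, AcOH (1:1.2), THF, 0 °C
Reagents that add atoms: none
Why: Fluoride attacks silicon of the silyl enol ether (desilylation) and the acetic acid buffer protonates the enolate at C3 at once, so that E1cB opening of ring C to the chalcone, which would scramble C2, gets no chance; MOM ethers are inert to buffered fluoride.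

Step 15
Reactants: 21 (2S)-6-[(1E,3S)-3,7-dimethylocta-1,6-dien-1-yl]-5,7-bis(methoxymethoxy)-2-[4-(methoxymethoxy)phenyl]-2,3-dihydro-4H-chromen-4-one
Product: 23 (2S)-6-[(1E,3S)-3,7-dimethylocta-1,6-dien-1-yl]-5,7-dihydroxy-2-(4-hydroxyphenyl)-2,3-dihydro-4H-chromen-4-one (CNP0150993.1), via 5,7,4′-tris-O-trimethylsilyl flavanone 22 (not isolated)
Conditions: Me3SiOTf (6 equiv), 2,2′-bipyridyl (9 equiv), CH2Cl2, 0 °C → rt; then H2O, rt
Reagents that add atoms: none
Why: Silyl triflate together with 2,2′-bipyridyl converts aromatic MOM ethers into aryl silyl ethers (Lewis-acid-mediated acetal cleavage) that hydrolyse on adding water, and the absence of protic acid should prevent both protonation of the electron-rich styrene between the two phenols and acid-induced opening of ring C.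

**Compound list**

1 | methyl (2E)-3-(4-hydroxyphenyl)prop-2-enoate | COC(=O)/C=C/c1ccc(O)cc1 | starting material
2 | methyl (2E)-3-[4-(methoxymethoxy)phenyl]prop-2-enoate | COCOc1ccc(/C=C/C(=O)OC)cc1 | intermediate
3 | (2E)-3-[4-(methoxymethoxy)phenyl]prop-2-en-1-ol | COCOc1ccc(/C=C/CO)cc1 | intermediate
4 | (2E)-3-[4-(methoxymethoxy)phenyl]prop-2-en-1-yl methyl carbonate | COCOc1ccc(/C=C/COC(=O)OC)cc1 | intermediate
5 | benzene-1,3,5-triol (phloroglucinol) | Oc1cc(O)cc(O)c1 | starting material
6 | 3,5-bis(methoxymethoxy)phenol | COCOc1cc(O)cc(OCOC)c1 | intermediate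
7 | [3,5-bis(methoxymethoxy)phenoxy]tri(propan-2-yl)silane | COCOc1cc(OCOC)cc(O[Si](C(C)C)(C(C)C)C(C)C)c1 | intermediate
8 | (3S)-3,7-dimethyloct-6-enal ((S)-citronellal) | CC(C)=CCC[C@H](C)CC=O | starting material
9 | 2,6-bis(methoxymethoxy)-4-(triisopropylsilyloxy)phenyllithium | [Li]c1c(OCOC)cc(O[Si](C(C)C)(C(C)C)C(C)C)cc1OCOC | intermediate
10 | (1RS,3S)-1-[2,6-bis(methoxymethoxy)-4-(triisopropylsilyloxy)phenyl]-3,7-dimethyloct-6-en-1-ol | CC(C)=CCC[C@H](C)CC(O)c1c(OCOC)cc(O[Si](C(C)C)(C(C)C)C(C)C)cc1OCOC | intermediate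
11 | {4-[(1E,3S)-3,7-dimethylocta-1,6-dien-1-yl]-3,5-bis(methoxymethoxy)phenoxy}tri(propan-2-yl)silane | CC(C)=CCC[C@H](C)/C=C/c1c(OCOC)cc(O[Si](C(C)C)(C(C)C)C(C)C)cc1OCOC | intermediate
12 | 4-[(1E,3S)-3,7-dimethylocta-1,6-dien-1-yl]-3,5-bis(methoxymethoxy)phenol | CC(C)=CCC[C@H](C)/C=C/c1c(OCOC)cc(O)cc1OCOC | intermediate
13 | 5-(1-ethoxyethoxy)-2-[(1E,3S)-3,7-dimethylocta-1,6-dien-1-yl]-1,3-bis(methoxymethoxy)benzene | CCOC(C)Oc1cc(OCOC)c(/C=C/[C@@H](C)CCC=C(C)C)c(OCOC)c1 | intermediate
14 | 2-(1-ethoxyethoxy)-5-[(1E,3S)-3,7-dimethylocta-1,6-dien-1-yl]-4,6-bis(methoxymethoxy)phenyllithium | [Li]c1c(OC(C)OCC)cc(OCOC)c(/C=C/[C@@H](C)CCC=C(C)C)c1OCOC | intermediate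
15 | 1-{6-(1-ethoxyethoxy)-3-[(1E,3S)-3,7-dimethylocta-1,6-dien-1-yl]-2,4-bis(methoxymethoxy)phenyl}ethan-1-one | CCOC(C)Oc1cc(OCOC)c(/C=C/[C@@H](C)CCC=C(C)C)c(OCOC)c1C(C)=O | intermediate
16 | 1-{6-hydroxy-3-[(1E,3S)-3,7-dimethylocta-1,6-dien-1-yl]-2,4-bis(methoxymethoxy)phenyl}ethan-1-one | CC(=O)c1c(O)cc(OCOC)c(/C=C/[C@@H](C)CCC=C(C)C)c1OCOC | intermediate
17 | sodium 2-acetyl-4-[(1E,3S)-3,7-dimethylocta-1,6-dien-1-yl]-3,5-bis(methoxymethoxy)phenolate | CC(=O)c1c([O-])cc(OCOC)c(/C=C/[C@@H](C)CCC=C(C)C)c1OCOC.[Na+] | intermediate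
18 | 1-{6-{[(1S)-1-[4-(methoxymethoxy)phenyl]prop-2-en-1-yl]oxy}-3-[(1E,3S)-3,7-dimethylocta-1,6-dien-1-yl]-2,4-bis(methoxymethoxy)phenyl}ethan-1-one | C=C[C@@H](c1ccc(OCOC)cc1)Oc1cc(OCOC)c(/C=C/[C@@H](C)CCC=C(C)C)c(OCOC)c1C(C)=O | intermediate
19 | tert-butyl{[1-(2-{[(1S)-1-[4-(methoxymethoxy)phenyl]prop-2-en-1-yl]oxy}-5-[(1E,3S)-3,7-dimethylocta-1,6-dien-1-yl]-4,6-bis(methoxymethoxy)phenyl)ethenyl]oxy}dimethylsilane | C=C[C@@H](c1ccc(OCOC)cc1)Oc1cc(OCOC)c(/C=C/[C@@H](C)CCC=C(C)C)c(OCOC)c1C(=C)O[Si](C)(C)C(C)(C)C | intermediate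
20 | tert-butyl({(2S)-6-[(1E,3S)-3,7-dimethylocta-1,6-dien-1-yl]-5,7-bis(methoxymethoxy)-2-[4-(methoxymethoxy)phenyl]-2H-chromen-4-yl}oxy)dimethylsilane | CC(C)(C)[Si](C)(C)OC1=C[C@@H](c2ccc(OCOC)cc2)Oc2cc(OCOC)c(/C=C/[C@@H](C)CCC=C(C)C)c(OCOC)c12 | intermediate
21 | (2S)-6-[(1E,3S)-3,7-dimethylocta-1,6-dien-1-yl]-5,7-bis(methoxymethoxy)-2-[4-(methoxymethoxy)phenyl]-2,3-dihydro-4H-chromen-4-one | CC(C)=CCC[C@H](C)/C=C/c1c(OCOC)cc2c(c1OCOC)C(=O)C[C@@H](c1ccc(OCOC)cc1)O2 | intermediate
22 | (2S)-6-[(1E,3S)-3,7-dimethylocta-1,6-dien-1-yl]-5,7-bis(trimethylsilyloxy)-2-[4-(trimethylsilyloxy)phenyl]-2,3-dihydro-4H-chromen-4-one | CC(C)=CCC[C@H](C)/C=C/c1c(O[Si](C)(C)C)cc2c(c1O[Si](C)(C)C)C(=O)C[C@@H](c1ccc(O[Si](C)(C)C)cc1)O2 | intermediate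
23 | (2S)-6-[(1E,3S)-3,7-dimethylocta-1,6-dien-1-yl]-5,7-dihydroxy-2-(4-hydroxyphenyl)-2,3-dihydro-4H-chromen-4-one | CC(C)=CCC[C@H](C)/C=C/c1c(O)cc2c(c1O)C(=O)C[C@@H](c1ccc(O)cc1)O2 | target

**Step count**

Total step count: 15.
Longest linear sequence: 12 steps (steps 4 to 15, from phloroglucinol); steps 1 to 3 make the cinnamyl carbonate that enters at step 11.

**Steps most likely to fail**

1. Step 13. The cyclisation onto the 1,1-disubstituted enol ether, which sits between two ortho oxygen substituents, may be slow. Catalyst decay, metathesis at the side-chain alkenes or thermal rearrangement of the allyl aryl ether could then compete. The fallback sets out from 16 and comes back to the route at 21. Condensation of 16 with N,N-dimethylformamide dimethyl acetal (toluene, 90 °C) should give the enaminone (2E)-3-(dimethylamino)-1-{6-hydroxy-3-[(1E,3S)-3,7-dimethylocta-1,6-dien-1-yl]-2,4-bis(methoxymethoxy)phenyl}prop-2-en-1-one F1. Brief warming with AcOH in toluene (60 °C) should close it, with loss of dimethylamine, to the chromone 6-[(1E,3S)-3,7-dimethylocta-1,6-dien-1-yl]-5,7-bis(methoxymethoxy)-4H-chromen-4-one F2. Rhodium-catalysed asymmetric 1,4-addition of commercial 4-(methoxymethoxy)phenylboronic acid would then give flavanone 21; the conditions are [Rh(OH)(cod)]2 with the enantiomer of an electron-poor atropisomeric bisphosphine that leads to 2S, toluene/H2O, 40 °C. Ring C is here closed at O1–C2 and the aryl group is added afterwards.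

2. Step 11. The electron-rich branched ether may ionise under the reaction conditions, eroding enantiomeric purity or isomerising to the linear cinnamyl ether, and the hindered, chelated aryloxide may react sluggishly. The fallback sets out from 16 and comes back at 18. Addition of CH2=CHMgBr to commercial 4-(methoxymethoxy)benzaldehyde (THF, 0 °C) gives racemic 1-[4-(methoxymethoxy)phenyl]prop-2-en-1-ol F3. Lipase-mediated acetylation (Candida antarctica lipase B, vinyl acetate) is expected to consume the R enantiomer and leave (1S)-1-[4-(methoxymethoxy)phenyl]prop-2-en-1-ol F4. Boc2O/DMAP then gives tert-butyl (1S)-1-[4-(methoxymethoxy)phenyl]prop-2-en-1-yl carbonate F5. Allylic etherification of 16 with F5 under [Cp*Ru(NCMe)3]PF6 catalysis, which is branch-selective and stereospecific with net retention, would give 18. The C2 configuration then comes from the resolved alcohol and not from a chiral catalyst.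

3. Step 7. The benzylic sulfamate may ionise to a cation stabilised by three oxygen substituents, which could be captured by the trisubstituted alkene (cyclisation) or by the carbamate nitrogen before a proton is lost. The fallback sets out from 10 and comes back at 11. Dess–Martin oxidation (CH2Cl2, NaHCO3) gives the ketone (3S)-1-[2,6-bis(methoxymethoxy)-4-(triisopropylsilyloxy)phenyl]-3,7-dimethyloct-6-en-1-one F6. Treatment with KN(SiMe3)2 and then PhNTf2 (THF, −78 °C) gives, through the Z enolate, the enol triflate (1Z,3S)-1-[2,6-bis(methoxymethoxy)-4-(triisopropylsilyloxy)phenyl]-3,7-dimethylocta-1,6-dien-1-yl trifluoromethanesulfonate F7. Palladium-catalysed formate reduction (Pd(OAc)2, PPh3, HCO2H, n-Bu3N, DMF, 60 °C) replaces the triflate by hydrogen with retention of alkene geometry and gives the E alkene 11 without a benzylic cation.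

**Further compounds**

F1 | step 13 | (2E)-3-(dimethylamino)-1-{6-hydroxy-3-[(1E,3S)-3,7-dimethylocta-1,6-dien-1-yl]-2,4-bis(methoxymethoxy)phenyl}prop-2-en-1-one | CN(C)/C=C/C(=O)c1c(O)cc(OCOC)c(/C=C/[C@@H](C)CCC=C(C)C)c1OCOC
F2 | step 13 | 6-[(1E,3S)-3,7-dimethylocta-1,6-dien-1-yl]-5,7-bis(methoxymethoxy)-4H-chromen-4-one | CC(C)=CCC[C@H](C)/C=C/c1c(OCOC)cc2occc(=O)c2c1OCOC
F3 | step 11 | racemic 1-[4-(methoxymethoxy)phenyl]prop-2-en-1-ol | C=CC(O)c1ccc(OCOC)cc1
F4 | step 11 | (1S)-1-[4-(methoxymethoxy)phenyl]prop-2-en-1-ol | C=C[C@H](O)c1ccc(OCOC)cc1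
F5 | step 11 | tert-butyl (1S)-1-[4-(methoxymethoxy)phenyl]prop-2-en-1-yl carbonate | C=C[C@H](OC(=O)OC(C)(C)C)c1ccc(OCOC)cc1
F6 | step 7 | (3S)-1-[2,6-bis(methoxymethoxy)-4-(triisopropylsilyloxy)phenyl]-3,7-dimethyloct-6-en-1-one | CC(C)=CCC[C@H](C)CC(=O)c1c(OCOC)cc(O[Si](C(C)C)(C(C)C)C(C)C)cc1OCOC
F7 | step 7 | (1Z,3S)-1-[2,6-bis(methoxymethoxy)-4-(triisopropylsilyloxy)phenyl]-3,7-dimethylocta-1,6-dien-1-yl trifluoromethanesulfonate | CC(C)=CCC[C@H](C)/C=C(\OS(=O)(=O)C(F)(F)F)c1c(OCOC)cc(O[Si](C(C)C)(C(C)C)C(C)C)cc1OCOC
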